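Compound numbers refer to the list after the steps. Ring A is the trioxygenated ring (C1 carries the carbinol, C3 and C4 the hydroxyls, C5 the ether oxygen), ring B the para-phenylene, ring C the 1,2,3-trisubstituted ring (C1 ethano bridge, C2 ether oxygen, C3 hydroxyl) and ring D the meta-phenylene. Cα is the carbinol carbon and Cβ its CH2 neighbour.

Remark on the chemistry: the aryl benzyl ketone 15 is assumed to be read by the transfer-hydrogenation catalyst like an aryl alkyl ketone, so that the (S,S)-diamine ligand gives the (S)-carbinol.

## Analysis of the target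

The target 24 is an 18-membered macrocycle in which four benzene rings are joined by two diaryl ether oxygens (C5 of ring A to ring B, C2 of ring C to ring D), one ethano bridge (ring B to C1 of ring C) and one CH(OH)–CH2 unit (Cα on ring A, Cβ on ring D). It has a single stereocentre, the (S)-configured Cα. No second centre can relay to it, so its configuration must come from a catalyst. Cα is benzylic and para to the C4 hydroxyl of ring A, so the free compound is a p-hydroxybenzyl alcohol that can ionise to a quinone methide under acid or strong base, with racemisation or elimination. Ring A also carries an air-sensitive catechol, so the last unmasking steps must be close to neutral. On rings A and C the free hydroxyls sit next to arylated oxygens, so each oxygen needs its own origin. The hard bond is the C2–O ether of ring C. It lies between the C1 ethano substituent and the C3 oxygen, a doubly ortho-substituted, electron-rich position where metal-mediated arylation is slow. The floppy 18-membered ring must also close in competition with oligomerisation. The plan rests on the contiguous C1–CH2, C2–O, C3–OH pattern of ring C. The C3 oxygen is carried as a formyl group, which makes a fluoride at C2 displaceable by the ring D phenoxide and is afterwards turned into the C3 hydroxyl by peracid oxidation.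

## Retrosynthetic reasoning

**24 back to 22.** The last two operations break no skeletal bond. The silyl ether on Cα of 23 is cleaved by buffered fluoride, and before that the two benzyl ethers on ring A of 22 are removed by hydrogenolysis. The silyl group stays on during hydrogenolysis so that its bulk shields the benzylic C–O bond. It leaves last, under conditions that are neither acidic nor basic, because only then is the C4 hydroxyl free and the quinone methide pathway open.

**22 back to 20.** The C3 hydroxyl of ring C is traced to a C3 formyl group through the aryl formate 21 (Dakin oxidation). The oxygen that would be hardest to distinguish from its C2 neighbour thus becomes a carbon substituent that can activate C2.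

**20 back to 19.** The C2(ring C)–O(ring D) bond is cut. This is the most hindered bond of the molecule, and addition–elimination is the one ether-forming mechanism that tolerates two ortho neighbours. Making this bond in the ring closure adds intramolecularity to that advantage. The forward reaction must let the single free phenoxide of 19 displace the single activated fluoride under dilution.

**19 back to 17.** The formyl group is carried as a dimethyl acetal and the ring D phenol as an allyl ether. Zerovalent palladium removes the allyl group (18) and weak aqueous acid the acetal (19), and neither touches the silyl or benzyl ethers.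

**17 back to 15.** The silyl ether comes from the (S)-alcohol 16, and the stereocentre is cut back to the ketone 15. An aryl ketone with one sp3 neighbour is a good substrate for asymmetric transfer hydrogenation, so the only stereocentre is set by a catalyst on an open-chain compound.

**15 back to 10 and 14.** The C(=O)–Cβ bond is cut. The acyl half is the Weinreb amide 10, made from the ester 9. The nucleophile is the benzylic Grignard reagent 14, made from chloride 13, alcohol 12 and 3-hydroxybenzyl alcohol 11. This puts the carbonyl on ring A, where the gallate ester already provides it.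

**9 back to 5 and 7.** The bond between the ethano carbon and C1 of ring C is cut. The alkylborane 8 from styrene 5 couples with aryl bromide 7 (B-alkyl Suzuki–Miyaura), so the bridge arrives saturated and no alkene has to be reduced next to benzyl ethers. Acetal 7 comes from 3-bromo-2-fluorobenzaldehyde 6.

**5 back to 1 and 3.** The ring A–O–ring B ether is cut at the ring B carbon. The phenoxide of 2 displaces fluoride from 4-fluorobenzaldehyde 3 to give 4, and the activating formyl group then becomes the vinyl carbon of 5 by methylenation. Phenol 2 comes from methyl gallate 1 by dibenzylation.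

## Alternatives that were turned down

**Alternative 1: enantioselective conjunctive coupling of two diaryl ether halves.**
- Disconnection: the ring A–Cα and Cβ–ring D bonds, with Cα and Cβ supplied by vinylboronic acid pinacol ester A4.
- Forward key step: the aryl bromide A2 is lithiated with t-BuLi and added to A4. The resulting ate complex couples with the ring D triflate A3 under Pd(OAc)2/MandyPhos through a 1,2-aryl shift, giving the (S)-boronate A1.
- For it: it is the most convergent plan. The stereocentre is set by catalysis in the very step that joins the halves, where the chosen route needs three steps (amide, Grignard addition, reduction). On these points it is stronger.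
- Against it: the step closes no ring. The hindered C2–O ether of ring C is already present in A3 and must be made beforehand by other means. After oxidation at boron, A1 still has to be ring-closed across its two masked formyl groups by a reductive carbonyl coupling and saturation, a macrocyclisation with low-valent titanium next to a benzylic C–O bond. Lithium halide from the exchange also inhibits the palladium step.
- Comparison: the chosen route gives up some convergence. In return its ring closure is itself the solution to the hindered ether, and only three operations follow it.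

**Alternative 2: [1,2]-Wittig ring contraction of a macrocyclic dibenzyl ether.**
- Disconnection: the Cα–Cβ bond, traced to the O–Cβ bond of the 19-membered stannyl ether A5.
- Forward key step: n-BuLi exchanges tin for lithium at Cα of A5 and the ring D benzyl group shifts from oxygen to carbon, giving the 18-membered carbinol A6.
- For it: the ring is first closed as a simple benzyl ether. A6 carries only silyl groups, so a single fluoride step would finish the synthesis, a shorter end-game than in the chosen route.
- Against it: the shift runs through a radical pair, and the lithiated Cα is benzylic and oxygen-substituted, hence configurationally labile, so the (S)-configuration is likely to erode. An enantioenriched stannane is needed anyway. Proton transfer to the other benzylic position, competing sigmatropic shifts and attack of the alkyllithium on the aryl silyl ethers are all plausible. Both diaryl ethers, the hindered one included, must be in place beforehand.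
- Comparison: the chosen route sets Cα by a catalytic reduction on an open chain and never exposes it to carbanion or radical chemistry.

**Alternative 3: oxidative phenol coupling for the ring A ether.**
- Disconnection: the bond between ring A and the ether oxygen to ring B.
- Forward key step: Tl(NO3)3 in methanol oxidises the dibromophenol ring of the seco bisphenol A7. The dichlorophenol oxygen attacks the bromine-bearing ring A carbon, and zinc/acetic acid work-up expels bromide to give A8.
- For it: it makes a diaryl ether ortho to a free phenol without an activated aryl halide, at low temperature and in a biomimetic sense. On mildness of the ring closure it is as good as or better than a hot carbonate SNAr.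
- Against it: stoichiometric trivalent thallium is needed, and four halogens serve as auxiliaries. The remaining bromide of A8 must later be converted into the C3 hydroxyl of ring A and the two chlorides removed. The oxidised ring A bears the CH(OSi) group in its para position, so quinoid intermediates can lose the benzylic hydrogen or add methanol at Cα and destroy the only stereocentre. The hindered ring C ether is again not addressed.
- Comparison: the chosen route uses polar two-electron chemistry with one nucleophile and one electrophile, and needs no halogen manipulation after ring closure.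

Key step: step 14

## Route

Step 1
Reactants: 1 methyl gallate
Product: 2 methyl 3,4-bis(benzyloxy)-5-hydroxybenzoate
Conditions: BnBr (2 equiv), K2CO3 (2 equiv), DMF, 0 °C to rt
Reagents that add atoms: benzyl bromide, BrCc1ccccc1
Why: Williamson etherification; the C4 hydroxyl (para to the ester) is the most acidic and reacts first, after which the second benzyl group can only enter at C3 or the equivalent C5, so two equivalents should give the 3,4-dibenzyl ether as the main product, to be separated from mono- and tribenzyl ethers.

Step 2
Reactants: 2 methyl 3,4-bis(benzyloxy)-5-hydroxybenzoate; 3 4-fluorobenzaldehyde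
Product: 4 methyl 3,4-bis(benzyloxy)-5-(4-formylphenoxy)benzoate
Conditions: K2CO3, DMF, 110 °C
Reagents that add atoms: none
Why: SNAr of the only phenoxide on a fluoride activated by the para formyl group; ester and benzyl ethers are inert to anhydrous carbonate.

Step 3
Reactants: 4 methyl 3,4-bis(benzyloxy)-5-(4-formylphenoxy)benzoate
Product: 5 methyl 3,4-bis(benzyloxy)-5-(4-vinylphenoxy)benzoate
Conditions: Ph3PCH3Br, KOtBu, THF, 0 °C to rt
Reagents that add atoms: methyltriphenylphosphonium bromide, C[P+](c1ccccc1)(c1ccccc1)c1ccccc1.[Br-]
Why: Wittig methylenation; the non-stabilised ylide reacts with the aldehyde far faster than with the aryl ester when no excess base is present.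

Step 4
Reactants: 6 3-bromo-2-fluorobenzaldehyde
Product: 7 1-bromo-3-(dimethoxymethyl)-2-fluorobenzene
Conditions: HC(OMe)3, TsOH·H2O (cat.), MeOH, rt
Reagents that add atoms: trimethyl orthoformate, COC(OC)OC; methanol, CO
Why: Acid-catalysed acetalisation driven by the orthoformate; the acetal masks the formyl group against borane, Grignard reagents and hydride transfer.

Step 5
Reactants: 5 methyl 3,4-bis(benzyloxy)-5-(4-vinylphenoxy)benzoate; 7 1-bromo-3-(dimethoxymethyl)-2-fluorobenzene
Product: 9 methyl 3,4-bis(benzyloxy)-5-(4-{2-[3-(dimethoxymethyl)-2-fluorophenyl]ethyl}phenoxy)benzoate, via B-alkyl-9-BBN adduct 8 (not isolated)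
Conditions: 9-BBN, THF, 0 °C to rt; then 7, PdCl2(dppf) (cat.), K3PO4 (aq.), DMF, 60 °C
Reagents that add atoms: 9-borabicyclo[3.3.1]nonane (9-BBN), B1C2CCCC1CCC2 (its boron is held in 8 only)
Why: Anti-Markovnikov hydroboration of the styrene puts boron on the terminal carbon, and the B-alkyl Suzuki–Miyaura coupling joins that sp3 carbon to C1 of ring C, giving the ethano bridge already saturated. Aryl fluoride, acetal, ester and benzyl ethers are inert to these conditions.

Step 6
Reactants: 9 methyl 3,4-bis(benzyloxy)-5-(4-{2-[3-(dimethoxymethyl)-2-fluorophenyl]ethyl}phenoxy)benzoate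
Product: 10 3,4-bis(benzyloxy)-5-(4-{2-[3-(dimethoxymethyl)-2-fluorophenyl]ethyl}phenoxy)-N-methoxy-N-methylbenzamide
Conditions: MeNH(OMe)·HCl, iPrMgCl, THF, −20 to 0 °C
Reagents that add atoms: N,O-dimethylhydroxylamine hydrochloride, CNOC.Cl
Why: Direct ester-to-Weinreb-amide conversion by the chloromagnesium amide formed in the flask; acetal, aryl fluoride and ethers are not attacked at this temperature.

Step 7
Reactants: 11 3-hydroxybenzyl alcohol
Product: 12 [3-(allyloxy)phenyl]methanol
Conditions: allyl bromide, K2CO3, acetone, reflux
Reagents that add atoms: allyl bromide, C=CCBr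
Why: Williamson etherification; carbonate deprotonates only the phenol, so the benzylic alcohol stays free.

Step 8
Reactants: 12 [3-(allyloxy)phenyl]methanol
Product: 13 1-(allyloxy)-3-(chloromethyl)benzene
Conditions: SOCl2, DMF (cat.), CH2Cl2, 0 °C to rt
Reagents that add atoms: thionyl chloride, O=S(Cl)Cl
Why: Chlorination of a benzylic alcohol through its chlorosulfite; the allyl aryl ether is stable.

Step 9
Reactants: 13 1-(allyloxy)-3-(chloromethyl)benzene; 10 3,4-bis(benzyloxy)-5-(4-{2-[3-(dimethoxymethyl)-2-fluorophenyl]ethyl}phenoxy)-N-methoxy-N-methylbenzamide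
Product: 15 2-[3-(allyloxy)phenyl]-1-[3,4-bis(benzyloxy)-5-(4-{2-[3-(dimethoxymethyl)-2-fluorophenyl]ethyl}phenoxy)phenyl]ethan-1-one, via benzylic Grignard reagent 14 (not isolated)
Conditions: Mg, 2-MeTHF, 0 °C (slow addition of 13); then 10, THF, −10 to 0 °C; aq. NH4Cl
Reagents that add atoms: magnesium, [Mg] (held in 14 only)
Why: Grignard addition to a Weinreb amide; the chelated tetrahedral adduct collapses to the ketone only on work-up, so no tertiary alcohol should form. Cold, slow formation of 14 limits Wurtz coupling.

Step 10
Reactants: 15 2-[3-(allyloxy)phenyl]-1-[3,4-bis(benzyloxy)-5-(4-{2-[3-(dimethoxymethyl)-2-fluorophenyl]ethyl}phenoxy)phenyl]ethan-1-one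
Product: 16 (1S)-2-[3-(allyloxy)phenyl]-1-[3,4-bis(benzyloxy)-5-(4-{2-[3-(dimethoxymethyl)-2-fluorophenyl]ethyl}phenoxy)phenyl]ethan-1-ol
Conditions: RuCl[(S,S)-TsDPEN](p-cymene) (cat.), HCO2H/Et3N (1:1), DMF, 40 °C
Reagents that add atoms: none
Why: Noyori asymmetric transfer hydrogenation; hydride and proton are delivered through a six-membered outer-sphere transition state in which the CH/π contact between the p-cymene ligand and ring A fixes the ketone face, so the (S,S)-ligand should give the (S)-carbinol. The formate medium is kept non-acidic so that the acetal survives; the allyl ether and aryl fluoride are not reduced.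

Step 11
Reactants: 16 (1S)-2-[3-(allyloxy)phenyl]-1-[3,4-bis(benzyloxy)-5-(4-{2-[3-(dimethoxymethyl)-2-fluorophenyl]ethyl}phenoxy)phenyl]ethan-1-ol
Product: 17 tert-butyldimethylsilyl ether of 16 at the (S)-carbinol
Conditions: TBSCl, imidazole, DMAP (cat.), DMF, rt to 40 °C
Reagents that add atoms: tert-butyldimethylsilyl chloride, CC(C)(C)[Si](C)(C)Cl
Why: Silylation of the secondary alcohol with the silyl chloride instead of a silyl triflate, which could activate the dimethyl acetal. The silyl ether protects the benzylic C–O bond through base, peracid and hydrogenolysis.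

Step 12
Reactants: 17 tert-butyldimethylsilyl ether of 16 at the (S)-carbinol
Product: 18 3-{(2S)-2-[3,4-bis(benzyloxy)-5-(4-{2-[3-(dimethoxymethyl)-2-fluorophenyl]ethyl}phenoxy)phenyl]-2-[(tert-butyldimethylsilyl)oxy]ethyl}phenol
Conditions: Pd(PPh3)4 (cat.), morpholine, THF, rt
Reagents that add atoms: none
Why: Tsuji–Trost deallylation; zerovalent palladium ionises the aryl allyl ether to a π-allyl complex that morpholine traps, leaving silyl ether, benzyl ethers and acetal untouched.

Step 13
Reactants: 18 3-{(2S)-2-[3,4-bis(benzyloxy)-5-(4-{2-[3-(dimethoxymethyl)-2-fluorophenyl]ethyl}phenoxy)phenyl]-2-[(tert-butyldimethylsilyl)oxy]ethyl}phenol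
Product: 19 3-[2-(4-{2,3-bis(benzyloxy)-5-[(1S)-1-[(tert-butyldimethylsilyl)oxy]-2-(3-hydroxyphenyl)ethyl]phenoxy}phenyl)ethyl]-2-fluorobenzaldehyde
Conditions: PPTS (cat.), acetone/H2O, 40 °C
Reagents that add atoms: water, O
Why: Acid-catalysed acetal hydrolysis; pyridinium tosylate is too weak an acid to ionise the benzylic silyl ether or to remove the silyl group, so Cα should keep its configuration.

Step 14
Reactants: 19 3-[2-(4-{2,3-bis(benzyloxy)-5-[(1S)-1-[(tert-butyldimethylsilyl)oxy]-2-(3-hydroxyphenyl)ethyl]phenoxy}phenyl)ethyl]-2-fluorobenzaldehyde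
Product: 20 (S)-configured 18-membered macrocyclic aldehyde: target skeleton with CHO at C3 of ring C, benzyl ethers at C3 and C4 of ring A and the TBS ether at Cα
Conditions: Cs2CO3, 4 Å molecular sieves, DMF, 80 °C, syringe-pump addition of 19 (final concentration about 1 mM)
Reagents that add atoms: none
Why: Cs2CO3 deprotonates the ring D phenol; the phenoxide adds to C2 of ring C to give a Meisenheimer anion whose charge is taken up by the ortho formyl group, and loss of fluoride restores the arene and forms the C2–O bond (SNAr, addition–elimination). The closest known reaction type is the macrocyclising SNAr of phenoxides onto ortho-formyl- or ortho-nitro-fluoroarenes used for cyclic diaryl ethers. The 18-membered ring is closed by this intramolecular O-arylation at an sp2 carbon that becomes a ring member. No stereocentre is created, and Cα, which has no acidic hydrogen and carries a base-stable silyl ether, should stay (S). Site selectivity is secured because C2–F is the only activated halide and the ring D hydroxyl the only free nucleophile. Cyclisation over oligomerisation is addressed by slow addition into a dilute hot carbonate suspension and by the loosely paired caesium phenoxide, and the medium is kept anhydrous and hydroxide-free to preserve the formyl group and the silyl ether. The two ortho substituents at C2 slow the attack little, since fluoride is small and the nucleophile approaches perpendicular to the ring plane.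

Step 15
Reactants: 20 (S)-configured 18-membered macrocyclic aldehyde
Product: 22 macrocyclic phenol (OH at C3 of ring C; benzyl ethers on ring A; TBS ether at Cα; S), via aryl formate 21 (not isolated)
Conditions: mCPBA, NaHCO3, CH2Cl2, 0 °C to rt; then K2CO3 (cat.), MeOH, 0 °C
Reagents that add atoms: meta-chloroperbenzoic acid (mCPBA), OOC(=O)c1cccc(Cl)c1
Why: Dakin (Baeyer–Villiger type) oxidation; the peracid adds to the formyl group and the aryl ring, made electron-rich by the ortho aryloxy group, migrates in the Criegee intermediate in preference to hydride, giving formate 21. Mild methanolysis then frees the phenol; benzyl and silyl ethers are inert to buffered peracid.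

Step 16
Reactants: 22 macrocyclic phenol (OH at C3 of ring C; benzyl ethers on ring A; TBS ether at Cα; S)
Product: 23 Cα-O-tert-butyldimethylsilyl ether of the target
Conditions: H2 (1 atm), Pd/C, EtOAc/EtOH, rt
Reagents that add atoms: none
Why: Hydrogenolysis of the two O-benzyl ethers in neutral solvent; the bulky silyl ether disfavours hydrogenolysis of the benzylic Cα–O bond, and diaryl ethers are inert.

Step 17
Reactants: 23 Cα-O-tert-butyldimethylsilyl ether of the target
Product: 24 target, (S)-configured macrocyclic tetraol CNP0333307.1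
Conditions: TBAF/AcOH (1:1), THF, 0 °C to rt
Reagents that add atoms: none
Why: Fluoride-mediated desilylation buffered with acetic acid, so that neither phenoxide nor strong acid is present and the quinone methide pathway stays closed. Only the Si–O bond is broken, so Cα keeps its (S)-configuration.

## Compound list

1 | methyl gallate | COC(=O)c1cc(O)c(O)c(O)c1 | starting material
2 | methyl 3,4-bis(benzyloxy)-5-hydroxybenzoate | COC(=O)c1cc(O)c(OCc2ccccc2)c(OCc2ccccc2)c1 | intermediate
3 | 4-fluorobenzaldehyde | O=Cc1ccc(F)cc1 | starting material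
4 | methyl 3,4-bis(benzyloxy)-5-(4-formylphenoxy)benzoate | COC(=O)c1cc(Oc2ccc(C=O)cc2)c(OCc2ccccc2)c(OCc2ccccc2)c1 | intermediate
5 | methyl 3,4-bis(benzyloxy)-5-(4-vinylphenoxy)benzoate | COC(=O)c1cc(Oc2ccc(C=C)cc2)c(OCc2ccccc2)c(OCc2ccccc2)c1 | intermediate
6 | 3-bromo-2-fluorobenzaldehyde | O=Cc1cccc(Br)c1F | starting material
7 | 1-bromo-3-(dimethoxymethyl)-2-fluorobenzene | COC(OC)c1cccc(Br)c1F | intermediate
8 | methyl 3,4-bis(benzyloxy)-5-{4-[2-(9-borabicyclo[3.3.1]nonan-9-yl)ethyl]phenoxy}benzoate | COC(=O)c1cc(Oc2ccc(CCB3C4CCCC3CCC4)cc2)c(OCc2ccccc2)c(OCc2ccccc2)c1 | intermediate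
9 | methyl 3,4-bis(benzyloxy)-5-(4-{2-[3-(dimethoxymethyl)-2-fluorophenyl]ethyl}phenoxy)benzoate | COC(=O)c1cc(Oc2ccc(CCc3cccc(C(OC)OC)c3F)cc2)c(OCc2ccccc2)c(OCc2ccccc2)c1 | intermediate
10 | 3,4-bis(benzyloxy)-5-(4-{2-[3-(dimethoxymethyl)-2-fluorophenyl]ethyl}phenoxy)-N-methoxy-N-methylbenzamide | CON(C)C(=O)c1cc(Oc2ccc(CCc3cccc(C(OC)OC)c3F)cc2)c(OCc2ccccc2)c(OCc2ccccc2)c1 | intermediate
11 | 3-hydroxybenzyl alcohol | OCc1cccc(O)c1 | starting material
12 | [3-(allyloxy)phenyl]methanol | OCc1cccc(OCC=C)c1 | intermediate
13 | 1-(allyloxy)-3-(chloromethyl)benzene | ClCc1cccc(OCC=C)c1 | intermediate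
14 | [3-(allyloxy)benzyl]magnesium chloride | Cl[Mg]Cc1cccc(OCC=C)c1 | intermediate
15 | 2-[3-(allyloxy)phenyl]-1-[3,4-bis(benzyloxy)-5-(4-{2-[3-(dimethoxymethyl)-2-fluorophenyl]ethyl}phenoxy)phenyl]ethan-1-one | C=CCOc1cccc(CC(=O)c2cc(Oc3ccc(CCc4cccc(C(OC)OC)c4F)cc3)c(OCc3ccccc3)c(OCc3ccccc3)c2)c1 | intermediate
16 | (1S)-2-[3-(allyloxy)phenyl]-1-[3,4-bis(benzyloxy)-5-(4-{2-[3-(dimethoxymethyl)-2-fluorophenyl]ethyl}phenoxy)phenyl]ethan-1-ol | C=CCOc1cccc(C[C@H](O)c2cc(Oc3ccc(CCc4cccc(C(OC)OC)c4F)cc3)c(OCc3ccccc3)c(OCc3ccccc3)c2)c1 | intermediate
17 | tert-butyldimethylsilyl ether of 16 at the (S)-carbinol | C=CCOc1cccc(C[C@H](O[Si](C)(C)C(C)(C)C)c2cc(Oc3ccc(CCc4cccc(C(OC)OC)c4F)cc3)c(OCc3ccccc3)c(OCc3ccccc3)c2)c1 | intermediate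
18 | 3-{(2S)-2-[3,4-bis(benzyloxy)-5-(4-{2-[3-(dimethoxymethyl)-2-fluorophenyl]ethyl}phenoxy)phenyl]-2-[(tert-butyldimethylsilyl)oxy]ethyl}phenol | Oc1cccc(C[C@H](O[Si](C)(C)C(C)(C)C)c2cc(Oc3ccc(CCc4cccc(C(OC)OC)c4F)cc3)c(OCc3ccccc3)c(OCc3ccccc3)c2)c1 | intermediate
19 | 3-[2-(4-{2,3-bis(benzyloxy)-5-[(1S)-1-[(tert-butyldimethylsilyl)oxy]-2-(3-hydroxyphenyl)ethyl]phenoxy}phenyl)ethyl]-2-fluorobenzaldehyde | Oc1cccc(C[C@H](O[Si](C)(C)C(C)(C)C)c2cc(Oc3ccc(CCc4cccc(C=O)c4F)cc3)c(OCc3ccccc3)c(OCc3ccccc3)c2)c1 | intermediate
20 | (S)-macrocyclic aldehyde: CHO at C3 of ring C, benzyl ethers at C3 and C4 of ring A, TBS ether at Cα | c3ccccc3COc1cc2cc(c1OCc3ccccc3)Oc1ccc(cc1)CCc1cccc(C=O)c1Oc1cccc(c1)C[C@@H]2O[Si](C)(C)C(C)(C)C | intermediate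
21 | (S)-macrocyclic aryl formate: OCHO at C3 of ring C, otherwise as 20 | c3ccccc3COc1cc2cc(c1OCc3ccccc3)Oc1ccc(cc1)CCc1cccc(OC=O)c1Oc1cccc(c1)C[C@@H]2O[Si](C)(C)C(C)(C)C | intermediate
22 | (S)-macrocyclic phenol: OH at C3 of ring C, otherwise as 20 | c3ccccc3COc1cc2cc(c1OCc3ccccc3)Oc1ccc(cc1)CCc1cccc(O)c1Oc1cccc(c1)C[C@@H]2O[Si](C)(C)C(C)(C)C | intermediate
23 | Cα-O-tert-butyldimethylsilyl ether of the target (S) | Oc1cc2cc(c1O)Oc1ccc(cc1)CCc1cccc(O)c1Oc1cccc(c1)C[C@@H]2O[Si](C)(C)C(C)(C)C | intermediate
24 | CNP0333307.1, (S)-macrocyclic tetraol | Oc1cc2cc(c1O)Oc1ccc(cc1)CCc1cccc(O)c1Oc1cccc(c1)C[C@@H]2O | target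

## Step count and risk

Total: 17 steps. Longest linear sequence: 14 steps from methyl gallate 1 (steps 1, 2, 3, 5, 6, 9, 10, 11, 12, 13, 14, 15, 16, 17). Step 4 and steps 7–8 are side branches.

**Step 14 (key step).** The most likely failure is intermolecular substitution outrunning ring closure, because the fluoride is activated by one formyl group only and is flanked by an alkyl group, so practical rates need heat. Prolonged heating then lets liberated fluoride strip the silyl ether. The fallback keeps the same two bond-forming reactions but swaps their roles: the SNAr becomes intermolecular and the B-alkyl Suzuki coupling closes the ring.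
- It sets out from styrene 5, which is converted as in step 6 into the styrene Weinreb amide F1.
- Addition of Grignard reagent 14 gives the styrene ketone F2, transfer hydrogenation as in step 10 the (S)-alcohol F3, silylation the silyl ether F4 and deallylation the styrene phenol F5.
- Intermolecular SNAr of F5 with an excess of 6 (K2CO3, DMF) gives the bromo aldehyde diaryl ether F6, which is protected as the dimethyl acetal F7 (HC(OMe)3, PPTS, MeOH).
- Hydroboration with 9-BBN gives the alkylborane F8, and intramolecular Suzuki–Miyaura coupling under dilution (PdCl2(dppf), K3PO4) gives the macrocyclic acetal F9.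
- Hydrolysis as in step 13 returns to the route at 20.

**Step 15.** Hydride instead of aryl migration would lead to the carboxylic acid, since an aryloxy group is a weaker donor than an alkoxy group. The peracid may also oxidise the electron-rich ring A. The fallback sets out from 20. MeMgBr gives the secondary alcohol F10 (mixture of epimers at the new carbinol), Dess–Martin oxidation the methyl ketone F11, and Baeyer–Villiger oxidation with mCPBA the aryl acetate F12, where aryl migrates reliably in preference to methyl. Methanolysis (K2CO3, MeOH) returns to the route at 22.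

**Step 10.** Poor facial selectivity is possible because both ketone substituents contain arenes, and hydride transfer to the electron-rich aryl ketone may be slow. Loss of the acetal in the formate medium would expose the aldehyde to reduction. The fallback sets out from 15 and changes the mode of control to Corey–Bakshi–Shibata reduction with (R)-2-methyl-CBS-oxazaborolidine and BH3·SMe2 in THF. Here the ketone is bound to a boron Lewis acid and the aryl group is placed by sterics, under non-acidic conditions. It returns to the route at 16 and makes no new compound.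

**Step 17.** With the C4 hydroxyl free, ionisation at Cα to a quinone methide (racemisation, elimination) and air oxidation of the catechol can occur during desilylation. The fallback sets out from 22 and reverses the order. Desilylation with TBAF while ring A is still benzylated, when no quinone methide can form, gives the dibenzyl carbinol F13. Neutral hydrogenolysis (H2, Pd/C, EtOAc) as the last step then returns to the route at 24.

**Step 5.** Incomplete transmetalation of the alkylborane, β-hydride elimination at the alkylpalladium stage or partial saponification of the ester by the aqueous base may erode the coupling. The fallback sets out from 5 and 7. Heck coupling (Pd(OAc)2, P(o-tol)3, Et3N, DMF) gives the (E)-stilbene F14, and diimide reduction (TsNHNH2, NaOAc, DME/H2O, reflux), which spares benzyl ethers and the aryl fluoride, returns to the route at 9.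

**Step 1.** Over- and under-alkylation of the three hydroxyls can leave little of the wanted dibenzyl ether. The fallback sets out from 1 and fixes the regiochemistry by protection.
- Dichlorodiphenylmethane gives the 3,4-diphenylmethylene ketal F15, and allylation of the remaining hydroxyl gives the allyl ether F16.
- Acid hydrolysis of the ketal gives the catechol F17, and dibenzylation gives the allyl dibenzyl ether F18.
- Deallylation (Pd(PPh3)4, morpholine) returns to the route at 2.

## Further compounds

F1 | step 14 | 3,4-bis(benzyloxy)-N-methoxy-N-methyl-5-(4-vinylphenoxy)benzamide | CON(C)C(=O)c1cc(Oc2ccc(C=C)cc2)c(OCc2ccccc2)c(OCc2ccccc2)c1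
F2 | step 14 | 2-[3-(allyloxy)phenyl]-1-[3,4-bis(benzyloxy)-5-(4-vinylphenoxy)phenyl]ethan-1-one | C=CCOc1cccc(CC(=O)c2cc(Oc3ccc(C=C)cc3)c(OCc3ccccc3)c(OCc3ccccc3)c2)c1
F3 | step 14 | (1S)-2-[3-(allyloxy)phenyl]-1-[3,4-bis(benzyloxy)-5-(4-vinylphenoxy)phenyl]ethan-1-ol | C=CCOc1cccc(C[C@H](O)c2cc(Oc3ccc(C=C)cc3)c(OCc3ccccc3)c(OCc3ccccc3)c2)c1
F4 | step 14 | tert-butyldimethylsilyl ether of F3 | C=CCOc1cccc(C[C@H](O[Si](C)(C)C(C)(C)C)c2cc(Oc3ccc(C=C)cc3)c(OCc3ccccc3)c(OCc3ccccc3)c2)c1
F5 | step 14 | 3-{(2S)-2-[3,4-bis(benzyloxy)-5-(4-vinylphenoxy)phenyl]-2-[(tert-butyldimethylsilyl)oxy]ethyl}phenol | Oc1cccc(C[C@H](O[Si](C)(C)C(C)(C)C)c2cc(Oc3ccc(C=C)cc3)c(OCc3ccccc3)c(OCc3ccccc3)c2)c1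
F6 | step 14 | 3-bromo-2-(3-{(2S)-2-[3,4-bis(benzyloxy)-5-(4-vinylphenoxy)phenyl]-2-[(tert-butyldimethylsilyl)oxy]ethyl}phenoxy)benzaldehyde | O=Cc1cccc(Br)c1Oc1cccc(C[C@H](O[Si](C)(C)C(C)(C)C)c2cc(Oc3ccc(C=C)cc3)c(OCc3ccccc3)c(OCc3ccccc3)c2)c1
F7 | step 14 | dimethyl acetal of F6 | COC(OC)c1cccc(Br)c1Oc1cccc(C[C@H](O[Si](C)(C)C(C)(C)C)c2cc(Oc3ccc(C=C)cc3)c(OCc3ccccc3)c(OCc3ccccc3)c2)c1
F8 | step 14 | B-alkyl-9-BBN adduct of F7 at the terminal vinyl carbon | COC(OC)c1cccc(Br)c1Oc1cccc(C[C@H](O[Si](C)(C)C(C)(C)C)c2cc(Oc3ccc(CCB4C5CCCC4CCC5)cc3)c(OCc3ccccc3)c(OCc3ccccc3)c2)c1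
F9 | step 14 | dimethyl acetal of macrocyclic aldehyde 20 | c3ccccc3COc1cc2cc(c1OCc3ccccc3)Oc1ccc(cc1)CCc1cccc(C(OC)OC)c1Oc1cccc(c1)C[C@@H]2O[Si](C)(C)C(C)(C)C
F10 | step 15 | macrocycle with 1-hydroxyethyl at C3 of ring C, otherwise as 20 | c3ccccc3COc1cc2cc(c1OCc3ccccc3)Oc1ccc(cc1)CCc1cccc(C(C)O)c1Oc1cccc(c1)C[C@@H]2O[Si](C)(C)C(C)(C)C
F11 | step 15 | macrocycle with acetyl at C3 of ring C, otherwise as 20 | c3ccccc3COc1cc2cc(c1OCc3ccccc3)Oc1ccc(cc1)CCc1cccc(C(C)=O)c1Oc1cccc(c1)C[C@@H]2O[Si](C)(C)C(C)(C)C
F12 | step 15 | macrocycle with acetoxy at C3 of ring C, otherwise as 20 | c3ccccc3COc1cc2cc(c1OCc3ccccc3)Oc1ccc(cc1)CCc1cccc(OC(C)=O)c1Oc1cccc(c1)C[C@@H]2O[Si](C)(C)C(C)(C)C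
F0 | step 10 | none | none
F13 | step 17 | (S)-macrocyclic carbinol with benzyl ethers at C3 and C4 of ring A and free OH at C3 of ring C | c3ccccc3COc1cc2cc(c1OCc3ccccc3)Oc1ccc(cc1)CCc1cccc(O)c1Oc1cccc(c1)C[C@@H]2O
F14 | step 5 | methyl 3,4-bis(benzyloxy)-5-(4-{(E)-2-[3-(dimethoxymethyl)-2-fluorophenyl]vinyl}phenoxy)benzoate | COC(=O)c1cc(Oc2ccc(/C=C/c3cccc(C(OC)OC)c3F)cc2)c(OCc2ccccc2)c(OCc2ccccc2)c1
F15 | step 1 | methyl 7-hydroxy-2,2-diphenyl-1,3-benzodioxole-5-carboxylate | COC(=O)c1cc(O)c2c(c1)OC(O2)(c1ccccc1)c1ccccc1
F16 | step 1 | methyl 7-(allyloxy)-2,2-diphenyl-1,3-benzodioxole-5-carboxylate | COC(=O)c1cc(OCC=C)c2c(c1)OC(O2)(c1ccccc1)c1ccccc1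
F17 | step 1 | methyl 3-(allyloxy)-4,5-dihydroxybenzoate | COC(=O)c1cc(OCC=C)c(O)c(O)c1
F18 | step 1 | methyl 3-(allyloxy)-4,5-bis(benzyloxy)benzoate | COC(=O)c1cc(OCC=C)c(OCc2ccccc2)c(OCc2ccccc2)c1
A1 | alternative 1 | (S)-1,2-diarylethyl pinacol boronate carrying all four rings, both formyl groups as dioxolanes | CC1(C)OB(OC1(C)C)[C@@H](Cc1cccc(c1)Oc1c(cccc1OCc1ccccc1)C1OCCO1)c1cc(OCc2ccccc2)c(OCc2ccccc2)c(c1)Oc1ccc(cc1)C1OCCO1
A2 | alternative 1 | 2-{4-[2,3-bis(benzyloxy)-5-bromophenoxy]phenyl}-1,3-dioxolane (ring A–O–ring B bromide) | Brc1cc(OCc2ccccc2)c(OCc2ccccc2)c(c1)Oc1ccc(cc1)C1OCCO1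
A3 | alternative 1 | 3-[2-(benzyloxy)-6-(1,3-dioxolan-2-yl)phenoxy]phenyl trifluoromethanesulfonate (ring C–O–ring D triflate) | O=S(=O)(Oc1cccc(c1)Oc1c(cccc1OCc1ccccc1)C1OCCO1)C(F)(F)F
A4 | alternative 1 | vinylboronic acid pinacol ester | C=CB1OC(C)(C)C(C)(C)O1
A5 | alternative 2 | 19-membered macrocyclic α-(tributylstannyl) dibenzyl ether, tris-TBS protected, (R) at the stannylated carbon | CC(C)(C)[Si](C)(C)Oc1cc2cc(c1O[Si](C)(C)C(C)(C)C)Oc1ccc(cc1)CCc1cccc(O[Si](C)(C)C(C)(C)C)c1Oc1cccc(c1)CO[C@@H]2[Sn](CCCC)(CCCC)CCCC
A6 | alternative 2 | tris-TBS ether of the target with free (S)-carbinol | CC(C)(C)[Si](C)(C)Oc1cc2cc(c1O[Si](C)(C)C(C)(C)C)Oc1ccc(cc1)CCc1cccc(O[Si](C)(C)C(C)(C)C)c1Oc1cccc(c1)C[C@@H]2O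
A7 | alternative 3 | seco bisphenol with 3,5-dibromo-4-hydroxyphenyl ring A and 3,5-dichloro-4-hydroxyphenyl ring B, (S)-OTBS, ring C O-benzyl | Oc1c(Br)cc(cc1Br)[C@@H](O[Si](C)(C)C(C)(C)C)Cc1cccc(c1)Oc1c(cccc1OCc1ccccc1)CCc1cc(Cl)c(O)c(Cl)c1
A8 | alternative 3 | macrocyclic diaryl ether with ring A bromide and ring B chlorides | Brc1cc2cc(c1O)Oc1c(Cl)cc(cc1Cl)CCc1cccc(OCc3ccccc3)c1Oc1cccc(c1)C[C@@H]2O[Si](C)(C)C(C)(C)C
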